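The readings are calculated from invented constants.

| setting | ochre | red | flask |
|---|---|---|---|
| X | 20 mM | 31 mM | 14 mM |
| D | 4.4 mM (held) | 4.4 mM (held) | 4.4 mM (held) |
| Z | 7.3 µM | 7.3 µM | 7.3 µM |
| remark | run made earlier | run made earlier |  |
| time |  |  | 30 h |

| run | time / h | Q / % | X / % |
|---|---|---|---|
| ochre | 8.00 | 7.9 | 91.5 |
| ochre | 12.0 | 9.2 | 90.3 |
| ochre | 15.0 | 10.2 | 89.8 |
| ochre | 25.0 | 11.3 | 88.0 |
| ochre | 40.0 | 13.3 | 87.1 |
| red | 8.00 | 7.6 | 91.7 |
| red | 12.0 | 9.9 | 90.7 |
| red | 15.0 | 10.2 | 90.0 |
| red | 25.0 | 11.9 | 88.2 |
| red | 40.0 | 12.8 | 86.8 |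

(readings scatter by 0.3 percentage points)

* the moment within 30 h at which there is most Q
* the amount of Q, in percent of the X charged, at that time
* the first time at which Q reaches 6.1%, in the same percent

**Impossible line.** X cannot be leaving these runs by a steady first-order loss. I work with the fraction left: the depth ℓ is the natural logarithm of X charged over X present, and a steady loss would make ℓ grow in step with time. From 8.00 h to 40.0 h, time grows by a factor 5.00. Yet ℓ, averaged over ochre and red, goes from 0.0877 to 0.140, a factor 1.60.

**Better guess.** Perhaps ℓ gains a fixed amount per doubling of time. The end readings give 0.0224, and I call this the doubling gain, d. But two points always make a line. So I test it at 15.0 h: d predicts X at 89.8%, the runs read 89.9%, and the scatter is 0.3 percentage points.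

**Other charge.** The flask holds 14 mM of X, a charge neither run had. But at 40.0 h ochre and red read 87.1% and 86.8%, so the loss looks first order in X, with a coefficient that falls as time passes, and I carry ℓ over unchanged. Q and X together average 100% there, so Q is what X lost, and it is still climbing. My peak therefore stands at 30 h, with 12.2%.

**Early end.** 6.1% of Q means ℓ = 0.0629, which is 1.11 doublings back from 8.00 h, or 3.72 h. The objection is real: the line reaches zero at 0.532 h, not at the start, so it must bend early, which would bring the time forward. D must also dissolve first, which would delay it. No reading lies that early, so I keep 3.72 h, loosely.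

**The forecast.** It gives 30 h and 12.1%, close to mine, but 5.2 h for the level, later than my time, adding that “there are no early data”.

**The flask.** Within the 30 h allowed, the flask has most Q at 30.0 h, with 12.2%, and it reaches 6.1% at 3.60 h. Z stands at 3.60% of its charge at 15.0 h and at half that, 1.83%, at 30.0 h.

    X + G + Z → Z + Q (k = 520 /M²/s)
    2 Z → L (k = 34.0 /M/s)
    D ⇌ G, rate k3*(csat - [G]) (kL = 0.00350 /s)

**Gain reused.** Starting from 3.60 h at ℓ = 0.0629, d gives 12.3% of Q at 30 h, against 12.2%. The same step to the neighbouring flask, left until 8.0 h, gives 8.49%, and that flask holds 8.35%.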